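A direct plan would assemble an open-chain triene ester A1 by a dianionic Ireland–Claisen rearrangement, close the seven-membered ring by olefin metathesis, add the five-membered ring by rhodium-catalysed hydroacylation (ketone A2), then add isopropylmagnesium chloride and acylate the tertiary alkoxide. Its weakest steps would be:
(1) the sigmatropic rearrangement that must set the quaternary methyl-bearing carbon and the ring-fusion CH in an open chain, where only enolate geometry and a chair preference decide, and which is reached after seven steps of little added complexity;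
(2) the hydroacylation that must close a trans-fused cyclopentanone on a hindered β-silyloxy aldehyde, a closure without close precedent that decarbonylation, β-elimination and epimerisation can undercut;
(3) the late isopropyl addition to the enolisable β-silyloxy ketone A2 and the acylation of the resulting crowded tertiary alkoxide, both on the most precious material.

**Plan of the new route.** Numbering: C1 = C(i-Pr)(OCOAr), C2, C3, C4 = C(CH3) (ring fusion), C5, C6, C7(CH3), C8, C9 (CHOH), C10 (ring-fusion CH); ring A is five-membered, ring B seven-membered.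
(a) The C1 O–acyl bond and C9–H are cut together: O1 and C9 stand 1,3 across C10 and cis on ring A, so the tertiary ester/secondary alcohol pair is what an Evans–Tishchenko reduction of the C1-hydroxy C9-ketone with the aromatic aldehyde would give.
(b) C6=C7 (metathesis) and C8–C9 (Grignard) open ring B.
(c) Ring A comes from the six-membered ring of (S)-terpinen-4-ol (C1–C4, C9, C10, methyl, isopropyl): axial allylation sets C4 in a ring, and a Wolff contraction expels C9.
Ring A arises before ring B. No open-chain rearrangement, no hydroacylation, no isopropyl addition (C1 is bought) and no acylation of the tertiary alcohol occur.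

Key step: step 10

Assumption: (S)-(+)-terpinen-4-ol is used enantiomerically pure (commercial material of lower optical purity would be enriched first); it supplies C1 in the absolute configuration of the target.

Step 1
Reactants: 1 (S)-(+)-terpinen-4-ol, (1S)-4-methyl-1-(propan-2-yl)cyclohex-3-en-1-ol
Product: 2 tert-butyldimethyl{[(1S)-4-methyl-1-(propan-2-yl)cyclohex-3-en-1-yl]oxy}silane
Conditions: TBSOTf (1.3 equiv), 2,6-lutidine (2 equiv), CH2Cl2, 0 → 23 °C
Reagents that add atoms: tert-butyldimethylsilyl trifluoromethanesulfonate, CC(C)(C)[Si](C)(C)OS(=O)(=O)C(F)(F)F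
Why: Silylation of the hindered tertiary alcohol with the silyl triflate and a non-nucleophilic base should give an ether that survives the oxidations ahead and, being bulky and a poor donor, does not chelate the Lewis acid of step 5.

Step 2
Reactants: 2 tert-butyldimethyl{[(1S)-4-methyl-1-(propan-2-yl)cyclohex-3-en-1-yl]oxy}silane
Product: 3 tert-butyldimethyl{[(1S,4S,6R)-1-methyl-4-(propan-2-yl)-7-oxabicyclo[4.1.0]heptan-4-yl]oxy}silane
Conditions: mCPBA (1.1 equiv), CH2Cl2, 0 °C
Reagents that add atoms: 3-chloroperoxybenzoic acid, OOC(=O)c1cccc(Cl)c1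
Why: Prilezhaev epoxidation of the only alkene should favour attack anti to the pseudoaxial silyloxy group (isomer shown), and because both oxirane carbons lose their configuration in steps 3 and 4 the oxirane epimer formed alongside is carried on and converges.

Step 3
Reactants: 3 tert-butyldimethyl{[(1S,4S,6R)-1-methyl-4-(propan-2-yl)-7-oxabicyclo[4.1.0]heptan-4-yl]oxy}silane
Product: 5 (1S,4R)-4-[(tert-butyldimethylsilyl)oxy]-1-methyl-4-(propan-2-yl)cyclohex-2-en-1-ol, via hydroxy selenide 4 (not isolated)
Conditions: (PhSe)2 (0.6 equiv), NaBH4 (1.3 equiv), EtOH, 23 → 78 °C; then THF, 30% aq. H2O2, 0 → 23 °C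
Reagents that add atoms: none
Why: Trans-diaxial SN2 opening of the epoxide by benzeneselenolate at its secondary carbon, oxidation to the selenoxide and syn-elimination, which can only run towards the future C9 because the carbinol carbon bears no hydrogen, should give the tertiary allylic alcohol (epoxide to allylic alcohol transposition).

Step 4
Reactants: 5 (1S,4R)-4-[(tert-butyldimethylsilyl)oxy]-1-methyl-4-(propan-2-yl)cyclohex-2-en-1-ol
Product: 6 (6R)-6-[(tert-butyldimethylsilyl)oxy]-3-methyl-6-(propan-2-yl)cyclohex-2-en-1-one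
Conditions: pyridinium chlorochromate C5H5NH[CrO3Cl] (2.5 equiv), 4 Å molecular sieves, CH2Cl2, 23 °C
Reagents that add atoms: pyridinium chlorochromate, [O-][Cr](=O)(=O)Cl.c1cc[nH+]cc1
Why: Oxidative 1,3-transposition of the tertiary allylic alcohol (Babler–Dauben oxidation: chromate ester, [3,3] shift, oxidation) should place the carbonyl on the future C9 next to the protected carbinol and leave C1 as the only stereocentre.

Step 5
Reactants: 6 (6R)-6-[(tert-butyldimethylsilyl)oxy]-3-methyl-6-(propan-2-yl)cyclohex-2-en-1-one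
Product: 9 (2R,5R)-2-hydroxy-5-methyl-2-(propan-2-yl)-5-(prop-2-en-1-yl)cyclohexan-1-one, via trichlorotitanium enolate 7 (not isolated), via silyl ether ketone 8 (not isolated)
Conditions: CH2=CHCH2SiMe3 (1.5 equiv), TiCl4 (1.1 equiv), CH2Cl2, −78 °C; H2O; then 48% aq. HF, MeCN, 23 °C
Reagents that add atoms: allyltrimethylsilane, C=CC[Si](C)(C)C
Why: Hosomi–Sakurai conjugate allylation builds the quaternary C4: in the half-chair with isopropyl equatorial and the non-chelating silyloxy group axial, the stereoelectronically preferred axial attack at C4 should deliver allyl trans to the C1 oxygen (cis to isopropyl), and hydrogen fluoride then frees the tertiary hydroxyl needed in step 7.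

Step 6
Reactants: 9 (2R,5R)-2-hydroxy-5-methyl-2-(propan-2-yl)-5-(prop-2-en-1-yl)cyclohexan-1-one
Product: 11 (2R,5R)-6-diazo-2-hydroxy-5-methyl-2-(propan-2-yl)-5-(prop-2-en-1-yl)cyclohexan-1-one, via trifluoroacetyl ketone 10 (not isolated)
Conditions: LiN(SiMe3)2 (2.2 equiv), THF, −78 °C; CF3CO2CH2CF3 (1.3 equiv); 5% aq. HCl; then MsN3 (1.5 equiv), Et3N (2 equiv), H2O (1 equiv), MeCN, 23 °C
Reagents that add atoms: methanesulfonyl azide, CS(=O)(=O)N=[N+]=[N-]
Why: Detrifluoroacetylative diazo transfer (Regitz-type) can only take place at the future C10, the single enolisable position because C1 is quaternary, and the lithium alkoxide of the free hydroxyl is inert at −78 °C.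

Step 7
Reactants: 11 (2R,5R)-6-diazo-2-hydroxy-5-methyl-2-(propan-2-yl)-5-(prop-2-en-1-yl)cyclohexan-1-one
Product: 14 (1R,2R,5R)-2-hydroxy-N-methoxy-N,5-dimethyl-2-(propan-2-yl)-5-(prop-2-en-1-yl)cyclopentane-1-carboxamide, via ketene 12 (not isolated), via β-lactone 13 (not isolated)
Conditions: hν (medium-pressure Hg lamp, Pyrex filter), THF (0.01 M), 0 °C; then MeNH(OMe)·HCl (3 equiv) and i-PrMgCl (6 equiv), THF, −20 → 0 °C; aq. NH4Cl
Reagents that add atoms: N,O-dimethylhydroxylamine hydrochloride, CNOC.Cl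
Why: Proposed new method: photochemical Wolff rearrangement of the cyclic 2-diazo ketone (locked s-cis, so C1 migrates in concert and with retention) contracts the six-membered ring to the five-membered ketene 12, and with no external nucleophile present the neighbouring C1 hydroxyl should add to the ketene carbonyl carbon to give β-lactone 13, which can only be cis-fused and so fixes C9 cis to the C1 oxygen (C10–H trans) instead of leaving C10 to a face-selective protonation; the closest known reaction types are the Wolff ring contraction with capture of the ketene by alcohols (inter- and intramolecular, to esters and larger lactones) and the closure of β-alkoxides onto activated acyl groups to β-lactones, and the magnesium amide then opens the strained lactone at the acyl carbon (known aminolysis) to the N-methoxy-N-methylamide.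

Step 8
Reactants: 14 (1R,2R,5R)-2-hydroxy-N-methoxy-N,5-dimethyl-2-(propan-2-yl)-5-(prop-2-en-1-yl)cyclopentane-1-carboxamide
Product: 15 1-[(1R,2R,5R)-2-hydroxy-5-methyl-2-(propan-2-yl)-5-(prop-2-en-1-yl)cyclopentyl]-3-methylbut-3-en-1-one
Conditions: CH2=C(CH3)CH2MgCl (3.5 equiv), THF, −78 → −20 °C; cold aq. NH4Cl
Reagents that add atoms: 2-methylallylmagnesium chloride, CC(=C)C[Mg]Cl
Why: Ketone synthesis from the N-methoxy-N-methylamide (Weinreb amide): the first equivalent only deprotonates the hydroxyl, the chelated tetrahedral magnesium intermediate stops after one addition, and a cold buffered quench should keep the β,γ-unsaturated ketone out of conjugation.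

Step 9
Reactants: 15 1-[(1R,2R,5R)-2-hydroxy-5-methyl-2-(propan-2-yl)-5-(prop-2-en-1-yl)cyclopentyl]-3-methylbut-3-en-1-one
Product: 16 (3R,3aR,8aR)-3-hydroxy-6,8a-dimethyl-3-(propan-2-yl)-2,3,3a,5,8,8a-hexahydroazulen-4(1H)-one
Conditions: second-generation Grubbs catalyst (5 mol %), 1,4-benzoquinone (10 mol %), CH2Cl2 (0.005 M), 40 °C
Reagents that add atoms: none
Why: Ring-closing olefin metathesis between the allyl group on C4 and the methallyl ketone should close ring B at the trisubstituted C6=C7 bond, the catalyst loading on the unhindered allyl group and benzoquinone suppressing ruthenium hydride isomerisation of the skipped enone.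

Step 10
Reactants: 16 (3R,3aR,8aR)-3-hydroxy-6,8a-dimethyl-3-(propan-2-yl)-2,3,3a,5,8,8a-hexahydroazulen-4(1H)-one; 17 4-[(tert-butyldimethylsilyl)oxy]benzaldehyde
Product: 19 (3R,3aS,4S,8aR)-4-hydroxy-6,8a-dimethyl-3-(propan-2-yl)-1,2,3,3a,4,5,8,8a-octahydroazulen-3-yl 4-[(tert-butyldimethylsilyl)oxy]benzoate, via samarium hemiacetal alkoxide 18 (not isolated)
Conditions: 17 (4 equiv), SmI2 (0.3 equiv, 0.1 M in THF), THF, −10 °C, dark; aq. NaHCO3
Reagents that add atoms: none
Why: Proposed new method: the trivalent samarium alkoxide generated from SmI2 and the aldehyde binds the β-hydroxy ketone, the C1 oxygen adds to a second molecule of 17 to give hemiacetal 18, and its C–H is passed as hydride to the C9 carbonyl through a six-membered chair (H, acetal C, O, C1, C10, C9), which turns the hemiacetal into the ester on the C1 oxygen and leaves a samarium alkoxide at C9 that is exchanged on turnover. The closest known reaction type is the Evans–Tishchenko reduction of secondary β-hydroxy ketones to anti-1,3-diol monoesters; what is new is the tertiary, isopropyl-flanked carbinol as the hemiacetal donor. No ring is closed. The one new stereocentre, C9, is controlled by C1 through C10: O1 and C9 are cis on ring A and ring B fixes C8, so hydride can only reach the carbonyl face that looks towards O1, which gives C9–H on the side of the C1 oxygen and the C9 hydroxyl anti to it (4S). The step needs hydride transfer to outrun retro-aldol opening of the tertiary aldol and migration of the aroyl group to the C9 oxygen; the rigid cis-1,3 arrangement made in step 7, the low temperature and the neutral samarium catalyst should secure this, and the electron-rich aldehyde is used in excess because its hemiacetal forms less readily. In one operation the step sets C9 and places the aroyl group on the hindered tertiary oxygen without any acylation.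

Step 11
Reactants: 19 (3R,3aS,4S,8aR)-4-hydroxy-6,8a-dimethyl-3-(propan-2-yl)-1,2,3,3a,4,5,8,8a-octahydroazulen-3-yl 4-[(tert-butyldimethylsilyl)oxy]benzoate
Product: 20 (3R,3aS,4S,6R,7S,8aR)-6,7-epoxy-4-hydroxy-6,8a-dimethyl-3-(propan-2-yl)decahydroazulen-3-yl 4-[(tert-butyldimethylsilyl)oxy]benzoate
Conditions: VO(acac)2 (5 mol %), t-BuOOH (1.5 equiv), CH2Cl2, 0 → 23 °C
Reagents that add atoms: tert-butyl hydroperoxide, CC(C)(C)OO
Why: Vanadium-catalysed hydroxyl-directed epoxidation of the homoallylic alcohol should deliver oxygen to the C6=C7 face syn to C9–OH, which is also the face away from the angular methyl group, and so set C6 and C7.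

Step 12
Reactants: 20 (3R,3aS,4S,6R,7S,8aR)-6,7-epoxy-4-hydroxy-6,8a-dimethyl-3-(propan-2-yl)decahydroazulen-3-yl 4-[(tert-butyldimethylsilyl)oxy]benzoate
Product: 21 (3R,3aS,4S,6R,7S,8aR)-6,7-epoxy-4-hydroxy-6,8a-dimethyl-3-(propan-2-yl)decahydroazulen-3-yl 4-hydroxybenzoate (CNP0264773.1)
Conditions: KHF2 (2 equiv), MeOH, 23 °C
Reagents that add atoms: none
Why: Bifluoride cleaves the aryl silyl ether selectively, and the weakly acidic medium forms no alkoxide, so the tertiary ester should not migrate to the C9 oxygen and the epoxide should stay closed.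

**Compound list**

1 | (1S)-4-methyl-1-(propan-2-yl)cyclohex-3-en-1-ol, (S)-(+)-terpinen-4-ol | CC1=CC[C@](O)(C(C)C)CC1 | starting material
2 | tert-butyldimethyl{[(1S)-4-methyl-1-(propan-2-yl)cyclohex-3-en-1-yl]oxy}silane | CC1=CC[C@](O[Si](C)(C)C(C)(C)C)(C(C)C)CC1 | intermediate
3 | tert-butyldimethyl{[(1S,4S,6R)-1-methyl-4-(propan-2-yl)-7-oxabicyclo[4.1.0]heptan-4-yl]oxy}silane (oxirane trans to the silyloxy group; its oxirane epimer is carried along and converges at 6) | C[C@]12CC[C@@](O[Si](C)(C)C(C)(C)C)(C(C)C)C[C@H]1O2 | intermediate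
4 | (1S,2S,4S)-4-[(tert-butyldimethylsilyl)oxy]-1-methyl-2-(phenylselanyl)-4-(propan-2-yl)cyclohexan-1-ol | C[C@]1(O)CC[C@@](O[Si](C)(C)C(C)(C)C)(C(C)C)C[C@@H]1[Se]c1ccccc1 | intermediate
5 | (1S,4R)-4-[(tert-butyldimethylsilyl)oxy]-1-methyl-4-(propan-2-yl)cyclohex-2-en-1-ol (with its C1 epimer from the minor epoxide) | C[C@]1(O)CC[C@@](O[Si](C)(C)C(C)(C)C)(C(C)C)C=C1 | intermediate
6 | (6R)-6-[(tert-butyldimethylsilyl)oxy]-3-methyl-6-(propan-2-yl)cyclohex-2-en-1-one | CC1=CC(=O)[C@](O[Si](C)(C)C(C)(C)C)(C(C)C)CC1 | intermediate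
7 | trichloro{[(3R,6R)-6-[(tert-butyldimethylsilyl)oxy]-3-methyl-6-(propan-2-yl)-3-(prop-2-en-1-yl)cyclohex-1-en-1-yl]oxy}titanium | C=CC[C@@]1(C)CC[C@@](O[Si](C)(C)C(C)(C)C)(C(C)C)C(O[Ti](Cl)(Cl)Cl)=C1 | intermediate
8 | (2R,5R)-2-[(tert-butyldimethylsilyl)oxy]-5-methyl-2-(propan-2-yl)-5-(prop-2-en-1-yl)cyclohexan-1-one | C=CC[C@@]1(C)CC[C@@](O[Si](C)(C)C(C)(C)C)(C(C)C)C(=O)C1 | intermediate
9 | (2R,5R)-2-hydroxy-5-methyl-2-(propan-2-yl)-5-(prop-2-en-1-yl)cyclohexan-1-one | C=CC[C@@]1(C)CC[C@@](O)(C(C)C)C(=O)C1 | intermediate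
10 | (2R,5R)-2-hydroxy-5-methyl-2-(propan-2-yl)-5-(prop-2-en-1-yl)-6-(trifluoroacetyl)cyclohexan-1-one (C6 not defined, enolised) | C=CC[C@@]1(C)CC[C@@](O)(C(C)C)C(=O)C1C(=O)C(F)(F)F | intermediate
11 | (2R,5R)-6-diazo-2-hydroxy-5-methyl-2-(propan-2-yl)-5-(prop-2-en-1-yl)cyclohexan-1-one | C=CC[C@@]1(C)CC[C@@](O)(C(C)C)C(=O)C1=[N+]=[N-] | intermediate
12 | [(2R,5R)-2-hydroxy-5-methyl-2-(propan-2-yl)-5-(prop-2-en-1-yl)cyclopentylidene]methanone (ketene) | C=CC[C@@]1(C)CC[C@@](O)(C(C)C)C1=C=O | intermediate
13 | (1R,2R,5R)-2-methyl-5-(propan-2-yl)-2-(prop-2-en-1-yl)-6-oxabicyclo[3.2.0]heptan-7-one (cis-fused β-lactone) | C=CC[C@@]1(C)CC[C@]2(C(C)C)OC(=O)[C@H]12 | intermediate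
14 | (1R,2R,5R)-2-hydroxy-N-methoxy-N,5-dimethyl-2-(propan-2-yl)-5-(prop-2-en-1-yl)cyclopentane-1-carboxamide | C=CC[C@@]1(C)CC[C@@](O)(C(C)C)[C@@H]1C(=O)N(C)OC | intermediate
15 | 1-[(1R,2R,5R)-2-hydroxy-5-methyl-2-(propan-2-yl)-5-(prop-2-en-1-yl)cyclopentyl]-3-methylbut-3-en-1-one | C=CC[C@@]1(C)CC[C@@](O)(C(C)C)[C@@H]1C(=O)CC(C)=C | intermediate
16 | (3R,3aR,8aR)-3-hydroxy-6,8a-dimethyl-3-(propan-2-yl)-2,3,3a,5,8,8a-hexahydroazulen-4(1H)-one (trans-fused; hydroxyl cis to the ketone carbon on ring A) | CC(C)[C@]1(O)CC[C@]2(C)CC=C(C)CC(=O)[C@H]21 | intermediate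
17 | 4-[(tert-butyldimethylsilyl)oxy]benzaldehyde | O=Cc1ccc(O[Si](C)(C)C(C)(C)C)cc1 | starting material
18 | hemiacetal of 16 and 17 at the C1 oxygen (present as its trivalent samarium alkoxide; drawn as the free hemiacetal, acetal carbon not defined) | CC(C)[C@]1(OC(O)c2ccc(O[Si](C)(C)C(C)(C)C)cc2)CC[C@]2(C)CC=C(C)CC(=O)[C@H]21 | intermediate
19 | (3R,3aS,4S,8aR)-4-hydroxy-6,8a-dimethyl-3-(propan-2-yl)-1,2,3,3a,4,5,8,8a-octahydroazulen-3-yl 4-[(tert-butyldimethylsilyl)oxy]benzoate | CC(C)[C@]1(OC(=O)c2ccc(O[Si](C)(C)C(C)(C)C)cc2)CC[C@]2(C)CC=C(C)C[C@H](O)[C@H]21 | intermediate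
20 | (3R,3aS,4S,6R,7S,8aR)-6,7-epoxy-4-hydroxy-6,8a-dimethyl-3-(propan-2-yl)decahydroazulen-3-yl 4-[(tert-butyldimethylsilyl)oxy]benzoate (oxirane oxygen cis to the secondary hydroxyl) | CC(C)[C@]1(OC(=O)c2ccc(O[Si](C)(C)C(C)(C)C)cc2)CC[C@]2(C)C[C@@H]3O[C@]3(C)C[C@H](O)[C@H]21 | intermediate
21 | (3R,3aS,4S,6R,7S,8aR)-6,7-epoxy-4-hydroxy-6,8a-dimethyl-3-(propan-2-yl)decahydroazulen-3-yl 4-hydroxybenzoate | CC(C)[C@]1(OC(=O)c2ccc(O)cc2)CC[C@]2(C)C[C@@H]3O[C@]3(C)C[C@H](O)[C@H]21 | target

**Count and risks**

Total steps: 12. Longest linear sequence: 12 (from 1; aldehyde 17 is purchased).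

The three steps most likely to fail:

Step 10 (Proposed new method). The tertiary aldol may open by retro-aldol cleavage under the samarium alkoxide, the crowded C1 oxygen may fail to add to the aldehyde, or the aroyl group may migrate to the C9 oxygen. The fallback sets out from 16 and returns at 19 with known chemistry. Hydroxyl-directed 1,3-anti reduction with Me4NBH(OAc)3 in MeCN/AcOH at −20 °C (hydride again delivered from the C1 oxygen) would give (3R,3aS,4S,8aR)-6,8a-dimethyl-3-(propan-2-yl)-1,2,3,3a,4,5,8,8a-octahydroazulene-3,4-diol F1. Its secondary hydroxyl would be silylated (Et3SiCl, imidazole) to the triethylsilyl ether F2. The potassium alkoxide of the tertiary hydroxyl (KN(SiMe3)2, THF, −78 → 0 °C) would be acylated with 4-[(tert-butyldimethylsilyl)oxy]benzoyl chloride F3 (from the commercial acid and (COCl)2) to the ester F4. Methanolysis of the triethylsilyl ether (pyridinium p-toluenesulfonate, MeOH) would then give 19.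

Step 7 (Proposed new method). The ketene may be consumed before the hydroxyl captures it, or the strained lactone may not close, which would leave C10 to an unselective protonation. The fallback sets out from 11 and returns at 16. Photolysis in the presence of N,O-dimethylhydroxylamine would give the amide as a mixture of 14 and its C10 epimer F5. LiAlH4 would reduce the mixture to the β-hydroxy aldehydes, which triethylamine would equilibrate through the enol to the hydrogen-bonded cis isomer F6 (the trans isomer eclipses the isopropyl group). Addition of 2-methylallylmagnesium chloride would give the diol F7 (both carbinol epimers), ring-closing metathesis the bicyclic diol F8, and Dess–Martin oxidation of the secondary alcohol the ketone 16.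

Step 5. Facial control may be lost if titanium bridges the carbonyl and silyloxy oxygens (ring flip) or strips the silyl group before the C–C bond forms. The fallback sets out from 6 and returns at 8. Allylmagnesium bromide would add 1,2 to the ketone anti to the silyloxy group (polar Felkin–Anh) to give the tertiary alcohol F9. Anionic oxy-Cope rearrangement (KH, 18-crown-6, THF) would then transfer the allyl group suprafacially to C4 and give, after protonation of the enolate, ketone 8.

**Further compounds**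

F1 | step 10 | (3R,3aS,4S,8aR)-6,8a-dimethyl-3-(propan-2-yl)-1,2,3,3a,4,5,8,8a-octahydroazulene-3,4-diol | CC(C)[C@]1(O)CC[C@]2(C)CC=C(C)C[C@H](O)[C@H]21
F2 | step 10 | (3R,3aS,4S,8aR)-6,8a-dimethyl-3-(propan-2-yl)-4-[(triethylsilyl)oxy]-1,2,3,3a,4,5,8,8a-octahydroazulen-3-ol | CC(C)[C@]1(O)CC[C@]2(C)CC=C(C)C[C@H](O[Si](CC)(CC)CC)[C@H]21
F3 | step 10 | 4-[(tert-butyldimethylsilyl)oxy]benzoyl chloride | O=C(Cl)c1ccc(O[Si](C)(C)C(C)(C)C)cc1
F4 | step 10 | (3R,3aS,4S,8aR)-6,8a-dimethyl-3-(propan-2-yl)-4-[(triethylsilyl)oxy]-1,2,3,3a,4,5,8,8a-octahydroazulen-3-yl 4-[(tert-butyldimethylsilyl)oxy]benzoate | CC(C)[C@]1(OC(=O)c2ccc(O[Si](C)(C)C(C)(C)C)cc2)CC[C@]2(C)CC=C(C)C[C@H](O[Si](CC)(CC)CC)[C@H]21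
F5 | step 7 | (1S,2R,5R)-2-hydroxy-N-methoxy-N,5-dimethyl-2-(propan-2-yl)-5-(prop-2-en-1-yl)cyclopentane-1-carboxamide | C=CC[C@@]1(C)CC[C@@](O)(C(C)C)[C@H]1C(=O)N(C)OC
F6 | step 7 | (1R,2R,5R)-2-hydroxy-5-methyl-2-(propan-2-yl)-5-(prop-2-en-1-yl)cyclopentane-1-carbaldehyde | C=CC[C@@]1(C)CC[C@@](O)(C(C)C)[C@@H]1C=O
F7 | step 7 | 1-[(1S,2R,5R)-2-hydroxy-5-methyl-2-(propan-2-yl)-5-(prop-2-en-1-yl)cyclopentyl]-3-methylbut-3-en-1-ol (both carbinol epimers) | C=CC[C@@]1(C)CC[C@@](O)(C(C)C)[C@@H]1C(O)CC(C)=C
F8 | step 7 | (3R,3aS,8aR)-6,8a-dimethyl-3-(propan-2-yl)-1,2,3,3a,4,5,8,8a-octahydroazulene-3,4-diol (both C4 epimers) | CC(C)[C@]1(O)CC[C@]2(C)CC=C(C)CC(O)[C@H]21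
F9 | step 5 | (1R,6R)-6-[(tert-butyldimethylsilyl)oxy]-3-methyl-6-(propan-2-yl)-1-(prop-2-en-1-yl)cyclohex-2-en-1-ol | C=CC[C@@]1(O)C=C(C)CC[C@@]1(O[Si](C)(C)C(C)(C)C)C(C)C
A1 | direct plan | methyl (2S,3S)-3-[(tert-butyldimethylsilyl)oxy]-5-methyl-2-[(3S)-3-methylhexa-1,5-dien-3-yl]hex-5-enoate | C=C[C@](C)(CC=C)[C@@H]([C@@H](O[Si](C)(C)C(C)(C)C)CC(C)=C)C(=O)OC
A2 | direct plan | (3aS,4S,8aR)-4-[(tert-butyldimethylsilyl)oxy]-6,8a-dimethyl-2,3a,4,5,8,8a-hexahydroazulen-3(1H)-one | O=C1CC[C@]2(C)CC=C(C)C[C@H](O[Si](C)(C)C(C)(C)C)[C@H]21
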